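I could not integrate this network by hand over the whole run, so I looked for a number that does not need its middle.

    substrate + coupling partner → open intermediate (k1 = 0.097 /M/min)
    coupling partner + fresh partner → second intermediate (k2 = 0.063 /M/min)
    open intermediate + second intermediate → target (k3 = 0.028 /M/min)
    target ⇌ isomer of the product (K4 = 0.36, k4 = 0.0012 /min)

all flasks: substrate 0.050 M

| flask | fresh partner | coupling partner | time | remark |
|---|---|---|---|---|
| epsilon | 2.00 equiv | 1.50 equiv (fed, over 4.00 d) | 5.0 d | a stirred flask in which coupling partner is dosed at a steady rate over 4.00 d without added volume, worked up at 5.0 d |
| delta | 2.00 equiv (fed, over 4.00 d) | 1.50 equiv | 5.0 d | all but fresh partner at the start; fresh partner goes in evenly over 4.00 d, the run ends at 5.0 d |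
| eta | 2.00 equiv | 1.50 equiv | 5.0 d | everything together in a closed stirred flask, run for 5.0 d |
| beta | 2.00 equiv | 1.50 equiv |  | one stirred flow tank at steady state, fed with the mixture as stated, mean residence time 5.0 d |

- the set-up with the highest share of target in all that became target or isomer of the product, at the outlet or at the end ("none" if the first two lie within 2 percentage points) (epsilon / delta / eta / beta / none)
- share of target in all that became target or isomer of the product, at the outlet or at the end, epsilon
- share of target in all that became target or isomer of the product, at the outlet or at the end, delta
- share of target in all that became target or isomer of the product, at the outlet or at the end, eta
- share of target in all that became target or isomer of the product, at the outlet or at the end, beta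

- the stated concentrations are those of everything mixed, before any reaction; amounts are the same in each set-up
- the feed brings no volume worth counting
- run time (epsilon): 5.0 d

Every set-up ends in the exchange between target and isomer of the product, so I turned that step's constants into times. The back constant is the forward one over the equilibrium constant:

0.00333 /min

Forward plus back, inverted, gives:

3.68 h

This is the settling time, the relaxation time in which the pair's departure from its equilibrium ratio shrinks by a factor e. The run lasts 32.6 settling times, so I expected thermodynamic control. My first way used the equilibrium constant:

share of target = 73.5%

My second way was a balance on isomer of the product in beta, the tank, where it is formed from target, returns, and washes out: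

forward constant × c(target) = (back constant + inverse residence time) × c(isomer of the product)

share of target = 74.3%

The two ways part by 0.79 percentage points. The equilibrium way cheats for the tank, since it sets the washout to zero, and the washout of 1.39 × 10⁻⁴ /min is small beside the back constant but is not nil. This gave me a rule for a pool of target plus isomer of the product that grows slowly against the settling time:

excess over equilibrium ≈ equilibrium share of isomer of the product × settling time / renewal time of the pool

A closed flask filling evenly over 5.0 d gets 0.81 points. I did not rank epsilon, delta and eta, for that needs the rate at which each pool fills late in the run, and I had not integrated it. My two figures part by less than the margin, so I committed to no winner.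

The forecast gave 74% for epsilon, 73.6% for delta, 73.6% for eta, 74.3% for beta and the verdict none, holding that “every set-up sits near the equilibrium share”.

The simulation gave 74.1% for epsilon, 73.6% for delta, 73.6% for eta, 74.3% for beta and the verdict none. With the exchange struck out both ways, eta and beta read 100% and 100%. Epsilon's reading stands 0.60 points above equilibrium, and the rule, run backwards with the settling time of 3.68 h, puts the renewal time of its pool at 6.98 d, with 8.25% of the substrate charged still present as open intermediate at the end.

The numbers are assumed; no experiment stands behind them.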